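Start from a small charge of second substrate: the noon run, with 18 mM, averages 68.5% target, in percent of the starting material charged, and the autumn run, with 26 mM, averages 60.8%, so the noon run reads more target than the autumn run.

common to all: starting material 35 mM; free catalyst 0.77 mM; impurity 0.12 mM
- noon: second substrate 18 mM; reagent 35 mM; run made earlier
- autumn: second substrate 26 mM; reagent 35 mM; run made earlier
- flask: second substrate 35.0 mM; reagent 35.0 mM; time 20 h

| run | time / h | target / % | starting material / % |
|---|---|---|---|
| noon | 3.00 | 67.8 | 30.8 |
| noon | 6.00 | 69.6 | 30.1 |
| noon | 10.0 | 69.8 | 29.7 |
| noon | 15.0 | 67.3 | 31.5 |
| noon | 20.0 | 69.2 | 31.2 |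
| noon | 25.0 | 67.2 | 30.6 |
| autumn | 2.00 | 61.3 | 38.1 |
| autumn | 3.00 | 59.0 | 40.3 |
| autumn | 4.00 | 60.2 | 38.9 |
| autumn | 6.00 | 60.2 | 39.0 |
| autumn | 10.0 | 62.5 | 37.3 |
| autumn | 15.0 | 62.0 | 38.3 |
| autumn | 25.0 | 60.5 | 38.3 |

(each reading ± 1 percentage point)

- the numbers in the tables scatter with a standard deviation of 1 percentage point
- the reaction counts as stopped when no species that holds the starting material changes by six tenths of a point or more over the second half of the time

1. the state of affairs at 20 h: stopped, and by what, or still going (all of the starting material has reacted / the reagent has run out first / no working catalyst is left / it is still moving / forward and back rates have come level)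
2. how much target there is at 20 h, in percent of the starting material charged

Turn the time first. The noon run reads 67.8% target at 3.00 h and 67.2% at 25.0 h, with a scatter of 1 percentage point, so by hand you expect no gain from waiting. Starting material, reagent, catalyst and impurity have the same charges in both runs and the flask, so the runs give no reading on turning them.

That leaves the second substrate. My reckoning assumes that it shares the reagent with the starting material, one for one, and that each run has used its whole reagent charge. In the noon run, 11.0 mM of reagent is then not in target. Now divide the two rates of loss. If each goes with its own amount, time drops out, and you keep one number. The noon readings give 1.25 and the autumn readings 1.27, so take 1.26 for the sharing ratio, a selectivity factor: the logarithm of the starting material fraction left over that of the second substrate fraction left.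

For the flask, weight each charge by the ratio: a first guess of 55.7% of the starting material reacted. The ratio then asks for 47.7% of the second substrate. Together they need 36.2 mM of reagent, more than the 35.0 mM charged. Scaled down, I expect 53.9% target, stopped by the reagent.

The forecast says no working catalyst is left and 55%, on the grounds that “the catalyst dies, with the second substrate hurting it”. On the stop, my reckoning differs.

The flask gives 53.8% target: the reagent has run out first. At 20.0 h, the flask holds 0% of its reagent charge, and free catalyst stands at 30.7% of the catalyst charged. The amounts left in the flask give a sharing ratio of 1.22.

    starting material + free catalyst ⇌ catalyst intermediate A (K = 25.0 /M, k = 314 /M/min)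
    reagent + catalyst intermediate A → free catalyst + target (k = 3030 /M/min)
    second substrate + free catalyst ⇌ catalyst intermediate B (K = 72.8 /M, k = 457 /M/min)
    reagent + catalyst intermediate B → free catalyst + second product (k = 388 /M/min)
    free catalyst + impurity → spent catalyst (k = 35100 /M/min)

Now take the neighbouring flask, with 8.8 mM of second substrate in place of 35.0 mM. The same steps give a first guess of 83.3% and, scaled to the reagent, 81.4% target. That neighbouring flask gives 81.8% target, with 0% of its reagent left.

(Readings and results were computed with constants of no real substance, noise included.)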